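(The runs stem from a simulated flask for substances that don't exist.)

Left-handed product grows out of a racemic charge under a single-handed catalyst, and I want to know how far right-handed substrate leads left-handed substrate among what is left after 3.0 d in green and amber.

| flask | left-handed substrate | right-handed substrate | reagent | free catalyst | impurity | remark | time |
|---|---|---|---|---|---|---|---|
| elm | 0.10 M | 0.10 M | 0.027 M | 50 µM | 10 µM | run made earlier |  |
| alder | 0.10 M | 0.10 M | 0.056 M | 50 µM | 10 µM | run made earlier |  |
| oak | 0.10 M | 0.10 M | 0.092 M | 50 µM | 10 µM | run made earlier |  |
| green | 0.10 M | 0.10 M | 0.110 M | 50 µM | 10 µM |  | 3.0 d |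
| amber | 0.10 M | 0.10 M | 0.0300 M | 50 µM | 10 µM |  | 3.0 d |

| run | time / h | right-handed substrate / % | left-handed substrate / % | left-handed product / % |
|---|---|---|---|---|
| elm | 10.0 | 48 | 48 | 4 |
| elm | 20.0 | 45 | 46 | 4 |
| elm | 30.0 | 47 | 46 | 8 |
| elm | 40.0 | 46 | 43 | 11 |
| elm | 48.0 | 49 | 45 | 8 |
| alder | 5.00 | 51 | 49 | 4 |
| alder | 12.0 | 44 | 38 | 9 |
| alder | 25.0 | 44 | 45 | 9 |
| alder | 40.0 | 41 | 41 | 15 |
| alder | 48.0 | 43 | 38 | 17 |
| oak | 5.00 | 45 | 42 | 5 |
| oak | 12.0 | 40 | 44 | 11 |
| oak | 25.0 | 41 | 39 | 21 |
| oak | 40.0 | 39 | 32 | 26 |
| oak | 48.0 | 37 | 35 | 25 |

(readings scatter by 2 percentage points)

- free catalyst is single-handed; left-handed substrate and right-handed substrate are mirror images of each other, charged as a racemate, each of them at the stated concentration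
- what was read earlier has a scatter of 2 percentage points, one standard deviation
- an excess is the difference of the two amounts in percent of their sum
- an excess is below zero if the other one leads

1. which one finishes higher in excess of right-handed substrate over left-handed substrate among what is left of the two ("neither" within 2 percentage points) (green / amber / neither)
2. excess of right-handed substrate over left-handed substrate among what is left of the two at the end, green
3. excess of right-handed substrate over left-handed substrate among what is left of the two at the end, amber

1. In oak at 48.0 h left-handed product reads 25%, yet left-handed substrate has lost 15 percentage points and right-handed substrate 13 points. Together these make 28 points, so the product agrees with the two losses within the scatter, and I take it that the substrates pass into each other.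

2. A gap, c(right-handed substrate) − c(left-handed substrate), then closes as it opens, so in a quasi-steady state it follows the present rate of making product, not the amount made. Oak's gap averages 2 points over its readings, a rough reading given the scatter. Dividing it by the mean rate of making left-handed product gives my memory time, 3.84 h.

3. The balance of the reagent in oak, taken at its last reading, reads 0.543 left-handed product per reagent charged, and the rise of product in oak reads as a time constant of 20.7 h; both carry the scatter of the readings.

4. So I estimate left-handed product near 29.9% in green and near 8.15% in amber at the asked time. Memory time times the remaining rate gives excesses of 0.244% in green and 0.0508% in amber, both below the margin, so I say neither.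

5. The forecast differs from my reckoning: it says green, with 6.5% for green and 1.6% for amber, on the ground that “Left-handed substrate is consumed only slightly faster”.

6. The flasks give neither, with 0.389% in green and 0.0857% in amber.

    free catalyst + impurity → spent catalyst B (k = 390 /M/s)
    reagent + catalyst intermediate B → free catalyst + right-handed product (k = 0.240 /M/s)
    reagent + catalyst intermediate A → free catalyst + left-handed product (k = 0.500 /M/s)
    2 free catalyst → spent catalyst A (k = 1.30 /M/s)
    free catalyst + right-handed substrate ⇌ catalyst intermediate B (K = 5.20 /M, k = 130 /M/s)
    free catalyst + left-handed substrate ⇌ catalyst intermediate A (K = 18.0 /M, k = 11.0 /M/s)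
    left-handed substrate ⇌ right-handed substrate (k = 5.50 × 10⁻⁵ /s)

7. Both results stand above my figures  of 0.244% and 0.0508%, yet below the margin. The neighbour is green read at 20 h, where the same memory time and the same decay of the rate give me 2.59%, which is more than that flask shows. Green read at 20 h holds less left-handed product than green read at 3.0 d, 21.2% against 33.5%, and a larger excess, 1.78%.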